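**Plan**
- Retrosynthesis of epiphorellic acid 1 (compound 1): take off three benzyl groups; cut the pentyl bond at position 6 of ring A back to an aryl chloride; cut the methyl ester back to the free acid; then cut together the diaryl ether bond at position 2 and the carboxyl bond at position 1 of ring A, leaving a chloroaryne, the ring B phenoxide and CO2.
- Enabling feature: ring A (numbered from the ester-bearing carbon as position 1, with the ether oxygen on position 2, the hydroxyl on position 4 and the pentyl on position 6) carries the hindered aryloxy group and the carboxyl carbon on neighbouring carbons, the two ends of an aryne triple bond. A chlorine placed on position 6 steers the addition and is later exchanged for pentyl.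
- Ring B (carboxyl on position 1, pentyl on 2, ether oxygen on 3, methoxy on 4, hydroxyl on 6) comes from olivetolic acid by para-hydroxylation.
- Forward order: no ring is built. The aryne precursor (three steps) and the ring B phenol (four steps) are made separately and joined with CO2 in step 8; esterification, Negishi pentylation and hydrogenolysis finish the chain.
- Stereochemistry: the target has no stereocentre and no stereogenic double bond; every selectivity question is regiochemical.

Key step: step 8

Assumption: olivetolic acid and n-pentylzinc bromide (THF solution) are treated as purchasable, and olivetolic acid is kept below 50 °C because 2,4-dihydroxybenzoic acids decarboxylate on heating.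

**Step 1**
Reactants: 2 4-(benzyloxy)phenol
Product: 3 4-(benzyloxy)-2-chlorophenol
Conditions: SO2Cl2 (1.0 equiv), i-Bu2NH (cat.), toluene, 0 °C → rt
Reagents that add atoms: sulfuryl chloride, O=S(=O)(Cl)Cl
Why: Electrophilic aromatic chlorination; the amine/SO2Cl2 system chlorinates ortho to the free hydroxyl of a para-blocked phenol, and one equivalent should stop at the monochloride.

**Step 2**
Reactants: 3 4-(benzyloxy)-2-chlorophenol
Product: 4 4-(benzyloxy)-2-bromo-6-chlorophenol
Conditions: NBS (1.0 equiv), i-Pr2NH (cat.), CH2Cl2, 0 °C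
Reagents that add atoms: N-bromosuccinimide, O=C1CCC(=O)N1Br
Why: Electrophilic aromatic bromination; the hydroxyl is the strongest director and its only free ortho position is the one expected to be brominated.

**Step 3**
Reactants: 4 4-(benzyloxy)-2-bromo-6-chlorophenol
Product: 7 4-(benzyloxy)-2-chloro-6-(trimethylsilyl)phenyl trifluoromethanesulfonate, via aryl trimethylsilyl ether 5 (not isolated), via lithium 2-silylphenoxide 6 (not isolated)
Conditions: HMDS, THF, 65 °C, then evaporate; n-BuLi (1.05 equiv), THF, −100 → −78 °C; Tf2O, −100 °C → rt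
Reagents that add atoms: hexamethyldisilazane, C[Si](C)(C)N[Si](C)(C)C; trifluoromethanesulfonic anhydride, O=S(=O)(OS(=O)(=O)C(F)(F)F)C(F)(F)F
Why: This is the standard route to ortho-silylaryl triflates (O-silylation, bromine–lithium exchange with 1,3 O-to-C silyl shift in a retro-Brook rearrangement, then O-triflation); the chlorine is meta to the lithiated carbon so no aryne can form here, and exchange at −100 °C should outrun any reaction at the benzyl ether.

**Step 4**
Reactants: 8 olivetolic acid (2,4-dihydroxy-6-pentylbenzoic acid); 9 benzyl bromide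
Product: 10 benzyl 2,4-dihydroxy-6-pentylbenzoate
Conditions: KHCO3, DMF, rt → 40 °C
Reagents that add atoms: benzyl bromide (compound 9), BrCc1ccccc1
Why: Carboxylate O-alkylation (SN2); KHCO3 deprotonates only the carboxylic acid, so both phenols should stay free.

**Step 5**
Reactants: 10 benzyl 2,4-dihydroxy-6-pentylbenzoate
Product: 11 benzyl 2-hydroxy-4-methoxy-6-pentylbenzoate
Conditions: MeI (1.1 equiv), K2CO3, acetone, rt → 40 °C
Reagents that add atoms: iodomethane, CI
Why: Williamson ether synthesis, regioselective because the 2-hydroxyl is hydrogen-bonded to the ester carbonyl while the 4-hydroxyl is the more acidic and accessible one, as in orsellinate esters.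

**Step 6**
Reactants: 11 benzyl 2-hydroxy-4-methoxy-6-pentylbenzoate
Product: 12 potassium 3-(benzyloxycarbonyl)-4-hydroxy-6-methoxy-2-pentylphenyl sulfate
Conditions: K2S2O8 (1.1 equiv), aq KOH (10%), pyridine, 5 °C → rt; pH 7, Et2O wash (recovers 11), n-BuOH extraction of the salt
Reagents that add atoms: potassium peroxydisulfate, [K+].[K+].[O-]S(=O)(=O)OOS(=O)(=O)[O-]
Why: Elbs persulfate oxidation; peroxydisulfate attacks the phenoxide at its free para position (between pentyl and methoxy) to give the aryl sulfate, which also masks the new oxygen, and the di-ortho-substituted, phenoxide-deactivated benzyl ester should resist cold aqueous alkali.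

**Step 7**
Reactants: 12 potassium 3-(benzyloxycarbonyl)-4-hydroxy-6-methoxy-2-pentylphenyl sulfate; 9 benzyl bromide
Product: 14 benzyl 6-(benzyloxy)-3-hydroxy-4-methoxy-2-pentylbenzoate (ring B phenol), via O-benzylated sulfate salt 13 (not isolated)
Conditions: BnBr, K2CO3, DMF, 60 °C; then 1 M HCl, dioxane, 70 °C
Reagents that add atoms: benzyl bromide (compound 9), BrCc1ccccc1
Why: Williamson benzylation of the remaining chelated phenol while the new oxygen is still a sulfate, followed by acid-catalysed hydrolysis of the aryl sulfate monoester, which is the usual way to turn an Elbs product into a hydroquinone mono-ether.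

**Step 8**
Reactants: 14 benzyl 6-(benzyloxy)-3-hydroxy-4-methoxy-2-pentylbenzoate; 7 4-(benzyloxy)-2-chloro-6-(trimethylsilyl)phenyl trifluoromethanesulfonate; 15 carbon dioxide
Product: 19 4-(benzyloxy)-2-[4-(benzyloxy)-3-(benzyloxycarbonyl)-6-methoxy-2-pentylphenoxy]-6-chlorobenzoic acid, via potassium phenoxide of ring B 16 (not isolated), via 5-(benzyloxy)-3-chlorobenzyne 17 (not isolated), via ortho-chloroaryl potassium adduct 18 (not isolated)
Conditions: 14 (1.3 equiv), KH, THF, 0 °C; then 18-crown-6, KF, CO2 (1 atm), slow addition of 7, THF, 0 °C → rt; 1 M HCl work-up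
Reagents that add atoms: carbon dioxide (compound 15), O=C=O
Why: Proposed new method: fluoride attacks silicon of 7 and triflate leaves to give aryne 17, the pre-formed potassium phenoxide 16 adds through oxygen to the aryne carbon remote from chlorine, and the ortho-chloroaryl anion 18 should be captured by dissolved CO2 before it finds a proton or expels chloride, so the aryl ether bond at position 2 and the carboxyl bond at position 1 of ring A form in one operation. The closest known reaction types are the KF/18-crown-6 coupling of arynes, amines and CO2 to anthranilic acids and the O-arylation of phenols by arynes from ortho-silylaryl triflates. No ring is closed and no stereocentre is created. The required regiochemistry (oxygen on position 2, carbon on position 1 of ring A) rests on the chlorine on position 6, which distorts and polarises the triple bond so that nucleophiles attack the distal carbon and charge builds next to the C–Cl bond, while the benzyloxy group on position 4, para to the carbanion carbon, has only a weak remote effect that should not override it. Making the phenoxide with KH (H2 lost) and working in THF removes the proton sources (phenol O–H, bifluoride, acetonitrile) that would quench 18 to the simple diaryl ether. The phenoxide, used in slight excess, should outcompete the product carboxylate for the aryne, and it has no free ortho or para position for Kolbe–Schmitt carboxylation.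

**Step 9**
Reactants: 19 4-(benzyloxy)-2-[4-(benzyloxy)-3-(benzyloxycarbonyl)-6-methoxy-2-pentylphenoxy]-6-chlorobenzoic acid
Product: 20 benzyl 6-(benzyloxy)-3-[5-(benzyloxy)-3-chloro-2-(methoxycarbonyl)phenoxy]-4-methoxy-2-pentylbenzoate
Conditions: MeI, K2CO3, DMF, rt
Reagents that add atoms: iodomethane, CI
Why: Carboxylate O-alkylation (SN2), the method of choice for a 2,6-disubstituted benzoic acid that resists Fischer esterification.

**Step 10**
Reactants: 20 benzyl 6-(benzyloxy)-3-[5-(benzyloxy)-3-chloro-2-(methoxycarbonyl)phenoxy]-4-methoxy-2-pentylbenzoate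
Product: 21 benzyl 6-(benzyloxy)-3-[5-(benzyloxy)-2-(methoxycarbonyl)-3-pentylphenoxy]-4-methoxy-2-pentylbenzoate
Conditions: n-pentylzinc bromide (1.5 equiv), Pd(OAc)2 (2 mol %), SPhos (4 mol %), THF/NMP, 65 °C
Reagents that add atoms: n-pentylzinc bromide, CCCCC[Zn]Br
Why: Negishi cross-coupling; a zerovalent palladium/SPhos catalyst should insert into the aryl chloride activated by the ortho ester, primary alkylzinc halides couple faster than β-hydride elimination with this ligand class, and esters and benzyl ethers are inert to the organozinc.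

**Step 11**
Reactants: 21 benzyl 6-(benzyloxy)-3-[5-(benzyloxy)-2-(methoxycarbonyl)-3-pentylphenoxy]-4-methoxy-2-pentylbenzoate
Product: 1 epiphorellic acid 1 (6-hydroxy-3-[5-hydroxy-2-(methoxycarbonyl)-3-pentylphenoxy]-4-methoxy-2-pentylbenzoic acid)
Conditions: H2 (1 atm), 10% Pd/C, EtOAc/MeOH, rt
Reagents that add atoms: none
Why: Catalytic hydrogenolysis should remove the two benzyl ethers and the benzyl ester while the methyl ester, diaryl ether and methoxy group stay intact, and room temperature avoids decarboxylation of the salicylic-type acid; it is placed after step 10 so that no C–Cl bond is exposed to hydrogen.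

**Compound list**
1 | epiphorellic acid 1 (6-hydroxy-3-[5-hydroxy-2-(methoxycarbonyl)-3-pentylphenoxy]-4-methoxy-2-pentylbenzoic acid) | CCCCCc1cc(O)cc(Oc2c(OC)cc(O)c(C(=O)O)c2CCCCC)c1C(=O)OC | target
2 | 4-(benzyloxy)phenol | Oc1ccc(OCc2ccccc2)cc1 | starting material
3 | 4-(benzyloxy)-2-chlorophenol | Oc1ccc(OCc2ccccc2)cc1Cl | intermediate
4 | 4-(benzyloxy)-2-bromo-6-chlorophenol | Oc1c(Cl)cc(OCc2ccccc2)cc1Br | intermediate
5 | [4-(benzyloxy)-2-bromo-6-chlorophenoxy]trimethylsilane | C[Si](C)(C)Oc1c(Cl)cc(OCc2ccccc2)cc1Br | intermediate (not isolated)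
6 | lithium 4-(benzyloxy)-2-chloro-6-(trimethylsilyl)phenoxide | [Li+].[O-]c1c(Cl)cc(OCc2ccccc2)cc1[Si](C)(C)C | intermediate (not isolated)
7 | 4-(benzyloxy)-2-chloro-6-(trimethylsilyl)phenyl trifluoromethanesulfonate | C[Si](C)(C)c1cc(OCc2ccccc2)cc(Cl)c1OS(=O)(=O)C(F)(F)F | intermediate
8 | olivetolic acid (2,4-dihydroxy-6-pentylbenzoic acid) | CCCCCc1cc(O)cc(O)c1C(=O)O | starting material
9 | benzyl bromide | BrCc1ccccc1 | starting material
10 | benzyl 2,4-dihydroxy-6-pentylbenzoate | CCCCCc1cc(O)cc(O)c1C(=O)OCc1ccccc1 | intermediate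
11 | benzyl 2-hydroxy-4-methoxy-6-pentylbenzoate | CCCCCc1cc(OC)cc(O)c1C(=O)OCc1ccccc1 | intermediate
12 | potassium 3-(benzyloxycarbonyl)-4-hydroxy-6-methoxy-2-pentylphenyl sulfate | CCCCCc1c(OS(=O)(=O)[O-])c(OC)cc(O)c1C(=O)OCc1ccccc1.[K+] | intermediate
13 | potassium 4-(benzyloxy)-3-(benzyloxycarbonyl)-6-methoxy-2-pentylphenyl sulfate | CCCCCc1c(OS(=O)(=O)[O-])c(OC)cc(OCc2ccccc2)c1C(=O)OCc1ccccc1.[K+] | intermediate (not isolated)
14 | benzyl 6-(benzyloxy)-3-hydroxy-4-methoxy-2-pentylbenzoate | CCCCCc1c(O)c(OC)cc(OCc2ccccc2)c1C(=O)OCc1ccccc1 | intermediate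
15 | carbon dioxide | O=C=O | starting material
16 | potassium 4-(benzyloxy)-3-(benzyloxycarbonyl)-6-methoxy-2-pentylphenoxide | CCCCCc1c([O-])c(OC)cc(OCc2ccccc2)c1C(=O)OCc1ccccc1.[K+] | intermediate (not isolated)
17 | 5-(benzyloxy)-3-chlorobenzyne | ClC1=CC(OCc2ccccc2)=CC#C1 | intermediate (not isolated)
18 | potassium 2-aryloxy-4-(benzyloxy)-6-chlorophenyl anion (aryl is protected ring B) | CCCCCc1c(Oc2cc(OCc3ccccc3)cc(Cl)[c-]2)c(OC)cc(OCc2ccccc2)c1C(=O)OCc1ccccc1.[K+] | intermediate (not isolated)
19 | 4-(benzyloxy)-2-[4-(benzyloxy)-3-(benzyloxycarbonyl)-6-methoxy-2-pentylphenoxy]-6-chlorobenzoic acid | OC(=O)c1c(Cl)cc(OCc2ccccc2)cc1Oc1c(OC)cc(OCc2ccccc2)c(C(=O)OCc2ccccc2)c1CCCCC | intermediate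
20 | benzyl 6-(benzyloxy)-3-[5-(benzyloxy)-3-chloro-2-(methoxycarbonyl)phenoxy]-4-methoxy-2-pentylbenzoate | COC(=O)c1c(Cl)cc(OCc2ccccc2)cc1Oc1c(OC)cc(OCc2ccccc2)c(C(=O)OCc2ccccc2)c1CCCCC | intermediate
21 | benzyl 6-(benzyloxy)-3-[5-(benzyloxy)-2-(methoxycarbonyl)-3-pentylphenoxy]-4-methoxy-2-pentylbenzoate | CCCCCc1cc(OCc2ccccc2)cc(Oc2c(OC)cc(OCc3ccccc3)c(C(=O)OCc3ccccc3)c2CCCCC)c1C(=O)OC | intermediate

**Step count**
Total: 11 steps. Longest linear sequence: 8 steps (steps 4–11, from olivetolic acid); the aryne branch is 7 steps (steps 1–3, then 8–11).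

**Steps most likely to fail**

1. Step 8 (the new three-component coupling). The aryl anion may be protonated before CO2 reaches it, the phenoxide may be held back as its carbonate so that the aryne is consumed by fluoride or by the product carboxylate, or chloride may be lost from the ortho-chloroaryl anion. The fallback uses known palladium-catalysed C–O coupling. It sets out from olivetolic acid 8 and phenol 14 and rejoins the route at 21, so that steps 1–3, 9 and 10 fall away. Olivetolic acid 8 would be esterified with MeI/KHCO3 in DMF to methyl 2,4-dihydroxy-6-pentylbenzoate F1. Benzylation at the non-chelated 4-hydroxyl (benzyl bromide 9, K2CO3, acetone) would give methyl 4-(benzyloxy)-2-hydroxy-6-pentylbenzoate F2. Triflation (Tf2O, pyridine, CH2Cl2, 0 °C) would give methyl 4-(benzyloxy)-2-pentyl-6-(trifluoromethylsulfonyloxy)benzoate F3. Slow addition of F3 to phenol 14 under Pd(OAc)2/t-BuXPhos, K3PO4, toluene, 100 °C should give the diaryl ether 21, with the pentyl group and methyl ester already in place.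

2. Step 6 (Elbs oxidation). Conversion may be low, the electron-rich phenoxide may be over-oxidised, the benzyl ester may be saponified in aqueous alkali, or the sulfate salt may be lost on isolation. The fallback replaces direct hydroxylation by halogenation, borylation and oxidation; it sets out from 11 and rejoins at 14, replacing steps 6 and 7. Phenol 11 would be benzylated (benzyl bromide 9, K2CO3, DMF, 60 °C) to benzyl 2-(benzyloxy)-4-methoxy-6-pentylbenzoate F4. NBS in MeCN should brominate para to the benzyloxy group, as 3,5-dialkoxytoluenes do, giving benzyl 6-(benzyloxy)-3-bromo-4-methoxy-2-pentylbenzoate F5. Miyaura borylation (B2pin2, Pd(OAc)2, SPhos, KOAc, dioxane, 100 °C) would give benzyl 6-(benzyloxy)-4-methoxy-2-pentyl-3-(4,4,5,5-tetramethyl-1,3,2-dioxaborolan-2-yl)benzoate F6. Oxidation with NaBO3 in THF/H2O at rt would then deliver phenol 14.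

3. Step 10 (Negishi pentylation). Oxidative addition into the chloride on the crowded, oxygen-rich ring may be slow, and β-hydride elimination from the pentylpalladium intermediate may reduce the C–Cl bond instead. The fallback replaces the alkyl coupling by an alkenyl coupling; it sets out from 20 and rejoins at the target 1. Suzuki–Miyaura coupling of 20 with (E)-pent-1-enylboronic acid pinacol ester (Pd(OAc)2, SPhos, K3PO4, toluene/H2O, 90 °C) would give benzyl 6-(benzyloxy)-3-{5-(benzyloxy)-2-(methoxycarbonyl)-3-[(E)-pent-1-en-1-yl]phenoxy}-4-methoxy-2-pentylbenzoate F7. Hydrogenation of F7 under the conditions of step 11 (H2, 10% Pd/C, EtOAc/MeOH, rt) should saturate the alkene and remove the three benzyl groups in the same operation to give 1.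

**Further compounds**
F1 | step 8 | methyl 2,4-dihydroxy-6-pentylbenzoate | CCCCCc1cc(O)cc(O)c1C(=O)OC
F2 | step 8 | methyl 4-(benzyloxy)-2-hydroxy-6-pentylbenzoate | CCCCCc1cc(OCc2ccccc2)cc(O)c1C(=O)OC
F3 | step 8 | methyl 4-(benzyloxy)-2-pentyl-6-(trifluoromethylsulfonyloxy)benzoate | CCCCCc1cc(OCc2ccccc2)cc(OS(=O)(=O)C(F)(F)F)c1C(=O)OC
F4 | step 6 | benzyl 2-(benzyloxy)-4-methoxy-6-pentylbenzoate | CCCCCc1cc(OC)cc(OCc2ccccc2)c1C(=O)OCc1ccccc1
F5 | step 6 | benzyl 6-(benzyloxy)-3-bromo-4-methoxy-2-pentylbenzoate | CCCCCc1c(Br)c(OC)cc(OCc2ccccc2)c1C(=O)OCc1ccccc1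
F6 | step 6 | benzyl 6-(benzyloxy)-4-methoxy-2-pentyl-3-(4,4,5,5-tetramethyl-1,3,2-dioxaborolan-2-yl)benzoate | CCCCCc1c(B2OC(C)(C)C(C)(C)O2)c(OC)cc(OCc2ccccc2)c1C(=O)OCc1ccccc1
F7 | step 10 | benzyl 6-(benzyloxy)-3-{5-(benzyloxy)-2-(methoxycarbonyl)-3-[(E)-pent-1-en-1-yl]phenoxy}-4-methoxy-2-pentylbenzoate | CCC/C=C/c1cc(OCc2ccccc2)cc(Oc2c(OC)cc(OCc3ccccc3)c(C(=O)OCc3ccccc3)c2CCCCC)c1C(=O)OC
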